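The route rests on reading the trans-3,4-disubstituted tetrahydrofuran as a reduced butenolide: C8' and C8 are the former α- and β-carbons, C9' the former lactone carbonyl and C9 the former γ-acetal carbon, while each of the two ring carbons carries a benzylic carbon (C7', C7). In one flask a lithiated aryl dithiane (a masked C7 ketone) adds to the β-carbon of (5R)-menthyloxybutenolide and the enolate so formed is benzylated, which forms C7–C8 and C7'–C8' and sets both ring stereocentres trans. The precursor set is the chiral butenolide, the O-benzylvanillin dithiane and the O-benzylvanillyl bromide. Diol formation, ring closure, unmasking, catalyst-controlled ketone reduction and debenzylation follow.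

Key step: step 6

Remark: lignan numbering is used (C7–C9 for the carbinol half, C7'–C9' for the benzyl half), and O-benzylvanillin is assumed to be purchased (otherwise one benzylation of vanillin with BnBr/K2CO3 precedes steps 3 and 4).

Step 1
Reactants: 1 furfural
Product: 3 5-hydroxyfuran-2(5H)-one (racemic), via furfural 2,5-endoperoxide 2 (not isolated)
Conditions: O2, rose bengal (disodium 4,5,6,7-tetrachloro-2',4',5',7'-tetraiodofluorescein, cat.), MeOH, visible light, rt
Reagents that add atoms: dioxygen O=O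
Why: Sensitised singlet-oxygen [4+2] photooxygenation of the furan gives endoperoxide 2, which methanol fragments with loss of the formyl carbon as methyl formate to leave the hydroxybutenolide; its C5 centre is racemic, which does not matter because it is equilibrated in step 2.

Step 2
Reactants: 3 5-hydroxyfuran-2(5H)-one; 4 (−)-menthol, (1R,2S,5R)-2-isopropyl-5-methylcyclohexanol
Product: 5 (5R)-5-[(1R,2S,5R)-menthyloxy]furan-2(5H)-one
Conditions: camphorsulfonic acid (cat.), toluene, reflux, Dean–Stark; crystallise from hexane, re-equilibrate the mother liquor with acid, recrystallise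
Reagents that add atoms: none
Why: Acid-catalysed acetalisation of the lactol (Fischer glycosidation type) gives both C5 epimers, which interconvert through the oxocarbenium ion, and because the (5R) epimer is the one that crystallises, crystallisation with recycling of the mother liquor should fix C5 as R.

Step 3
Reactants: 6 4-benzyloxy-3-methoxybenzaldehyde (O-benzylvanillin); 7 propane-1,3-dithiol
Product: 8 2-(4-benzyloxy-3-methoxyphenyl)-1,3-dithiane
Conditions: BF3·OEt2 (cat.), CH2Cl2, 0 °C → rt
Reagents that add atoms: none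
Why: Lewis-acid-catalysed dithioacetalisation of the aromatic aldehyde installs the acidic C7–H needed for umpolung and creates no stereocentre.

Step 4
Reactants: 6 4-benzyloxy-3-methoxybenzaldehyde
Product: 9 (4-benzyloxy-3-methoxyphenyl)methanol
Conditions: NaBH4, MeOH, 0 °C
Reagents that add atoms: none
Why: Borohydride reduction of the aldehyde to the benzylic alcohol is chemoselective and forms no stereocentre.

Step 5
Reactants: 9 (4-benzyloxy-3-methoxyphenyl)methanol
Product: 10 4-benzyloxy-3-methoxybenzyl bromide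
Conditions: PBr3 (0.4 equiv), Et2O, 0 °C
Reagents that add atoms: phosphorus tribromide BrP(Br)Br
Why: Bromination of the electron-rich benzylic alcohol with PBr3 (phosphite ester formation, then displacement by bromide) gives the alkylating agent, which is used soon after isolation because such bromides slowly self-condense.

Step 6
Reactants: 8 2-(4-benzyloxy-3-methoxyphenyl)-1,3-dithiane; 5 (5R)-5-[(1R,2S,5R)-menthyloxy]furan-2(5H)-one; 10 4-benzyloxy-3-methoxybenzyl bromide
Product: 13 (3R,4R,5R)-3-(4-benzyloxy-3-methoxybenzyl)-4-[2-(4-benzyloxy-3-methoxyphenyl)-1,3-dithian-2-yl]-5-[(1R,2S,5R)-menthyloxy]dihydrofuran-2(3H)-one, via 2-lithio-1,3-dithiane 11 (not isolated), via lithium lactone enolate 12 (not isolated)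
Conditions: n-BuLi (1.05 equiv), THF, −78 °C; then 5, −78 °C; then 10, DMPU, −78 → −20 °C; aq NH4Cl
Reagents that add atoms: none
Why: n-BuLi removes the C2 proton of 8 to give the sulfur- and aryl-stabilised carbanion 11, which adds in a conjugate sense to the β-carbon of 5 (C7–C8 bond) and leaves lithium enolate 12, and 12 is then C-alkylated by bromide 10 in an SN2 reaction (C7'–C8' bond). The closest known reaction type is the tandem Michael addition–enolate alkylation of lithiated 2-aryl-1,3-dithianes on 5-alkoxyfuran-2(5H)-ones. No ring is closed. C8 is controlled by the C5 menthyloxy group of the flat butenolide, which shields its own face so that 11 enters trans to it, and C8' is controlled by the bulky dithianyl group just placed on C8, which sends 10 to the opposite face of the enolate, so the trans,trans (3R,4R,5R) lactone should result. The step needs 1,4- rather than 1,2-addition, which the soft, delocalised and hindered carbanion at −78 °C should secure, and clean C-monoalkylation, which the reactive benzylic bromide with DMPU as cosolvent should secure. The acetal carbon should survive because the menthyloxy group is not β to the enolate carbon, so no elimination pathway is open.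

Step 7
Reactants: 13 (3R,4R,5R)-3-(4-benzyloxy-3-methoxybenzyl)-4-[2-(4-benzyloxy-3-methoxyphenyl)-1,3-dithian-2-yl]-5-[(1R,2S,5R)-menthyloxy]dihydrofuran-2(3H)-one
Product: 15 (2R,3R)-2-(4-benzyloxy-3-methoxybenzyl)-3-[2-(4-benzyloxy-3-methoxyphenyl)-1,3-dithian-2-yl]butane-1,4-diol, via C9 aldehyde 14 (not isolated)
Conditions: LiAlH4, THF, 0 °C → rt; aq NaOH work-up
Reagents that add atoms: none
Why: LiAlH4 reduction of the acylal-type lactone opens the ring to the C9' carbinol, the freed C9 hemiacetal expels menthoxide to give aldehyde 14, and a further hydride reduces it, so both former ring carbons become primary alcohols while C8 and C8' stay untouched because the transient aldehyde should be reduced faster than it enolises.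

Step 8
Reactants: 15 (2R,3R)-2-(4-benzyloxy-3-methoxybenzyl)-3-[2-(4-benzyloxy-3-methoxyphenyl)-1,3-dithian-2-yl]butane-1,4-diol
Product: 17 2-(4-benzyloxy-3-methoxyphenyl)-2-[(3R,4R)-4-(4-benzyloxy-3-methoxybenzyl)tetrahydrofuran-3-yl]-1,3-dithiane, via C9' monotosylate 16 (not isolated)
Conditions: NaH (2.5 equiv), THF, 0 °C; TsCl (1.05 equiv, slow addition), 0 °C → rt
Reagents that add atoms: none
Why: Monosulfonylation of the less hindered primary alkoxide followed by intramolecular Williamson etherification (5-exo-tet) by the other alkoxide closes the tetrahydrofuran, the same ring arising whichever hydroxyl is sulfonylated; because C7 is still a dithiane there is no third hydroxyl to close a competing ring, the alkoxide should outpace the dithiane sulfur as internal nucleophile, and neither stereocentre takes part.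

Step 9
Reactants: 17 2-(4-benzyloxy-3-methoxyphenyl)-2-[(3R,4R)-4-(4-benzyloxy-3-methoxybenzyl)tetrahydrofuran-3-yl]-1,3-dithiane
Product: 18 (4-benzyloxy-3-methoxyphenyl)[(3R,4R)-4-(4-benzyloxy-3-methoxybenzyl)tetrahydrofuran-3-yl]methanone
Conditions: PhI(OCOCF3)2 (1.5 equiv), MeCN/H2O 9:1, 0 °C → rt
Reagents that add atoms: water O
Why: Oxidative hydrolysis of the dithioacetal by the hypervalent iodine reagent (S-activation, opening to an aryl-stabilised thionium ion, capture by water) releases the ketone without base, and since C8 next to the new carbonyl already sits trans to the C8' substituent, the more stable arrangement, its configuration should hold.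

Step 10
Reactants: 18 (4-benzyloxy-3-methoxyphenyl)[(3R,4R)-4-(4-benzyloxy-3-methoxybenzyl)tetrahydrofuran-3-yl]methanone
Product: 19 (R)-(4-benzyloxy-3-methoxyphenyl)[(3R,4R)-4-(4-benzyloxy-3-methoxybenzyl)tetrahydrofuran-3-yl]methanol
Conditions: (S)-Me-CBS oxazaborolidine [(S)-1-methyl-3,3-diphenyltetrahydro-1H,3H-pyrrolo[1,2-c][1,3,2]oxazaborole, 0.3 equiv], BH3·SMe2 (1.0 equiv), THF, −20 °C; MeOH quench
Reagents that add atoms: none
Why: Corey–Bakshi–Shibata reduction, in which the ketone binds the ring boron of the (S)-oxazaborolidine with the aryl group as the large substituent turned away from the catalyst and the nitrogen-bound borane delivers hydride to the Si face, should set C7 as R under catalyst control, which is relied on because the intrinsic bias of the neighbouring ring stereocentre C8 is small and of uncertain sense.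

Step 11
Reactants: 19 (R)-(4-benzyloxy-3-methoxyphenyl)[(3R,4R)-4-(4-benzyloxy-3-methoxybenzyl)tetrahydrofuran-3-yl]methanol
Product: 20 (R)-(4-hydroxy-3-methoxyphenyl)[(3R,4R)-4-(4-hydroxy-3-methoxybenzyl)tetrahydrofuran-3-yl]methanol
Conditions: H2 (1 atm), 10% Pd/C, EtOAc, rt, stopped at full conversion
Reagents that add atoms: none
Why: Heterogeneous catalytic hydrogenolysis cleaves the two aryl benzyl ethers, which under neutral conditions in EtOAc should react well before the secondary benzylic C7–O bond, and no stereocentre is involved.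

Compound list
1 | furfural | O=Cc1ccco1 | starting material
2 | furfural 2,5-endoperoxide (2,3,7-trioxabicyclo[2.2.1]hept-5-ene-1-carbaldehyde) | O=CC12OOC(C=C1)O2 | intermediate
3 | 5-hydroxyfuran-2(5H)-one (racemic) | O=C1C=CC(O)O1 | intermediate
4 | (−)-menthol, (1R,2S,5R)-2-isopropyl-5-methylcyclohexanol | C[C@@H]1CC[C@H]([C@@H](C1)O)C(C)C | starting material
5 | (5R)-5-[(1R,2S,5R)-menthyloxy]furan-2(5H)-one | O=C1C=C[C@H](O[C@@H]2C[C@H](C)CC[C@H]2C(C)C)O1 | intermediate
6 | 4-benzyloxy-3-methoxybenzaldehyde | COc1cc(C=O)ccc1OCc1ccccc1 | starting material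
7 | propane-1,3-dithiol | SCCCS | starting material
8 | 2-(4-benzyloxy-3-methoxyphenyl)-1,3-dithiane | COc1cc(C2SCCCS2)ccc1OCc1ccccc1 | intermediate
9 | (4-benzyloxy-3-methoxyphenyl)methanol | COc1cc(CO)ccc1OCc1ccccc1 | intermediate
10 | 4-benzyloxy-3-methoxybenzyl bromide | COc1cc(CBr)ccc1OCc1ccccc1 | intermediate
11 | 2-lithio-2-(4-benzyloxy-3-methoxyphenyl)-1,3-dithiane | [Li]C1(c2ccc(OCc3ccccc3)c(OC)c2)SCCCS1 | intermediate
12 | lithium enolate of (4R,5R)-4-[2-(4-benzyloxy-3-methoxyphenyl)-1,3-dithian-2-yl]-5-menthyloxydihydrofuran-2(3H)-one | [Li]OC1=C[C@@H](C2(c3ccc(OCc4ccccc4)c(OC)c3)SCCCS2)[C@H](O[C@@H]2C[C@H](C)CC[C@H]2C(C)C)O1 | intermediate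
13 | (3R,4R,5R)-3-(4-benzyloxy-3-methoxybenzyl)-4-[2-(4-benzyloxy-3-methoxyphenyl)-1,3-dithian-2-yl]-5-[(1R,2S,5R)-menthyloxy]dihydrofuran-2(3H)-one | COc1cc(C[C@H]2C(=O)O[C@@H](O[C@@H]3C[C@H](C)CC[C@H]3C(C)C)[C@@H]2C2(c3ccc(OCc4ccccc4)c(OC)c3)SCCCS2)ccc1OCc1ccccc1 | intermediate
14 | (2R,3R)-3-(4-benzyloxy-3-methoxybenzyl)-2-[2-(4-benzyloxy-3-methoxyphenyl)-1,3-dithian-2-yl]-4-hydroxybutanal | COc1cc(C[C@@H](CO)[C@H](C=O)C2(c3ccc(OCc4ccccc4)c(OC)c3)SCCCS2)ccc1OCc1ccccc1 | intermediate
15 | (2R,3R)-2-(4-benzyloxy-3-methoxybenzyl)-3-[2-(4-benzyloxy-3-methoxyphenyl)-1,3-dithian-2-yl]butane-1,4-diol | COc1cc(C[C@@H](CO)[C@H](CO)C2(c3ccc(OCc4ccccc4)c(OC)c3)SCCCS2)ccc1OCc1ccccc1 | intermediate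
16 | (2R,3R)-2-(4-benzyloxy-3-methoxybenzyl)-3-[2-(4-benzyloxy-3-methoxyphenyl)-1,3-dithian-2-yl]-4-hydroxybutyl 4-methylbenzenesulfonate | COc1cc(C[C@@H](COS(=O)(=O)c2ccc(C)cc2)[C@H](CO)C2(c3ccc(OCc4ccccc4)c(OC)c3)SCCCS2)ccc1OCc1ccccc1 | intermediate
17 | 2-(4-benzyloxy-3-methoxyphenyl)-2-[(3R,4R)-4-(4-benzyloxy-3-methoxybenzyl)tetrahydrofuran-3-yl]-1,3-dithiane | COc1cc(C[C@H]2COC[C@@H]2C2(c3ccc(OCc4ccccc4)c(OC)c3)SCCCS2)ccc1OCc1ccccc1 | intermediate
18 | (4-benzyloxy-3-methoxyphenyl)[(3R,4R)-4-(4-benzyloxy-3-methoxybenzyl)tetrahydrofuran-3-yl]methanone | COc1cc(C[C@H]2COC[C@@H]2C(=O)c2ccc(OCc3ccccc3)c(OC)c2)ccc1OCc1ccccc1 | intermediate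
19 | (R)-(4-benzyloxy-3-methoxyphenyl)[(3R,4R)-4-(4-benzyloxy-3-methoxybenzyl)tetrahydrofuran-3-yl]methanol | COc1cc(C[C@H]2COC[C@@H]2[C@@H](O)c2ccc(OCc3ccccc3)c(OC)c2)ccc1OCc1ccccc1 | intermediate
20 | (R)-(4-hydroxy-3-methoxyphenyl)[(3R,4R)-4-(4-hydroxy-3-methoxybenzyl)tetrahydrofuran-3-yl]methanol | COc1cc(C[C@H]2COC[C@@H]2[C@@H](O)c2ccc(O)c(OC)c2)ccc1O | target

Total step count: 11. Longest linear sequence: 8 steps (steps 1, 2, 6, 7, 8, 9, 10, 11 from furfural; the branch from 6 through steps 4 and 5 is equally long).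

Steps most likely to fail

The key step, step 6, carries the main risk. The enolate may be trapped incompletely or unselectively: proton exchange between enolate 12 and the bromide or the product, alkylation of unreacted carbanion 11 by 10, or some 1,2-addition would all erode the one-pot outcome. The fallback separates the two bond formations. Starting from 8 and 5, carbanion 11 is added to 5 as before, but the enolate is protonated at −78 °C with aq NH4Cl and the trans mono-adduct (4R,5R)-4-[2-(4-benzyloxy-3-methoxyphenyl)-1,3-dithian-2-yl]-5-[(1R,2S,5R)-menthyloxy]dihydrofuran-2(3H)-one F1 is isolated. Its enolate is then regenerated with LiN(i-Pr)2 in THF/DMPU at −78 °C and alkylated with 10 anti to the dithianyl group, which returns to the route at 13.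

Step 10 may show poor facial selectivity at C7. The catalyst may discriminate too little between the aryl group and the branched ring substituent, or the preference of the catalyst and that of the C8 stereocentre may oppose each other. The fallback relies on substrate control followed by inversion. Starting from 18, reduction with LiBH(s-Bu)3 in THF at −78 °C should follow the Felkin–Anh preference, expected to give mainly the (7S) epimer, (S)-(4-benzyloxy-3-methoxyphenyl)[(3R,4R)-4-(4-benzyloxy-3-methoxybenzyl)tetrahydrofuran-3-yl]methanol F2, if C8' acts as the large substituent. Mitsunobu esterification with 4-nitrobenzoic acid (PPh3, diisopropyl azodicarboxylate, toluene, 0 °C) should invert C7 to give (R)-(4-benzyloxy-3-methoxyphenyl)[(3R,4R)-4-(4-benzyloxy-3-methoxybenzyl)tetrahydrofuran-3-yl]methyl 4-nitrobenzoate F3. Methanolysis with K2CO3 (cat.) in MeOH returns to the route at 19.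

Step 11 may over-reduce: hydrogenolytic cleavage of the electron-rich benzylic C7–O bond can compete with removal of the benzyl ethers. The fallback exchanges the phenol protecting groups before the carbinol exists. Starting from 18, hydrogenolysis (H2, 10% Pd/C, EtOAc) at the ketone stage, where no benzylic C–O bond is at risk, gives (4-hydroxy-3-methoxyphenyl)[(3R,4R)-4-(4-hydroxy-3-methoxybenzyl)tetrahydrofuran-3-yl]methanone F4. Silylation (TBSCl, imidazole, DMF) gives [4-(tert-butyldimethylsilyloxy)-3-methoxyphenyl]{(3R,4R)-4-[4-(tert-butyldimethylsilyloxy)-3-methoxybenzyl]tetrahydrofuran-3-yl}methanone F5. Reduction under the conditions of step 10 gives (R)-[4-(tert-butyldimethylsilyloxy)-3-methoxyphenyl]{(3R,4R)-4-[4-(tert-butyldimethylsilyloxy)-3-methoxybenzyl]tetrahydrofuran-3-yl}methanol F6. Desilylation with Bu4NF buffered with AcOH in THF at 0 °C returns to the route at 20.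

Further compounds
F1 | step 6 | (4R,5R)-4-[2-(4-benzyloxy-3-methoxyphenyl)-1,3-dithian-2-yl]-5-[(1R,2S,5R)-menthyloxy]dihydrofuran-2(3H)-one | O=C1C[C@@H](C2(c3ccc(OCc4ccccc4)c(OC)c3)SCCCS2)[C@H](O[C@@H]2C[C@H](C)CC[C@H]2C(C)C)O1
F2 | step 10 | (S)-(4-benzyloxy-3-methoxyphenyl)[(3R,4R)-4-(4-benzyloxy-3-methoxybenzyl)tetrahydrofuran-3-yl]methanol | COc1cc(C[C@H]2COC[C@@H]2[C@H](O)c2ccc(OCc3ccccc3)c(OC)c2)ccc1OCc1ccccc1
F3 | step 10 | (R)-(4-benzyloxy-3-methoxyphenyl)[(3R,4R)-4-(4-benzyloxy-3-methoxybenzyl)tetrahydrofuran-3-yl]methyl 4-nitrobenzoate | COc1cc(C[C@H]2COC[C@@H]2[C@@H](OC(=O)c2ccc(cc2)[N+](=O)[O-])c2ccc(OCc3ccccc3)c(OC)c2)ccc1OCc1ccccc1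
F4 | step 11 | (4-hydroxy-3-methoxyphenyl)[(3R,4R)-4-(4-hydroxy-3-methoxybenzyl)tetrahydrofuran-3-yl]methanone | COc1cc(C[C@H]2COC[C@@H]2C(=O)c2ccc(O)c(OC)c2)ccc1O
F5 | step 11 | [4-(tert-butyldimethylsilyloxy)-3-methoxyphenyl]{(3R,4R)-4-[4-(tert-butyldimethylsilyloxy)-3-methoxybenzyl]tetrahydrofuran-3-yl}methanone | COc1cc(C[C@H]2COC[C@@H]2C(=O)c2ccc(O[Si](C)(C)C(C)(C)C)c(OC)c2)ccc1O[Si](C)(C)C(C)(C)C
F6 | step 11 | (R)-[4-(tert-butyldimethylsilyloxy)-3-methoxyphenyl]{(3R,4R)-4-[4-(tert-butyldimethylsilyloxy)-3-methoxybenzyl]tetrahydrofuran-3-yl}methanol | COc1cc(C[C@H]2COC[C@@H]2[C@@H](O)c2ccc(O[Si](C)(C)C(C)(C)C)c(OC)c2)ccc1O[Si](C)(C)C(C)(C)C
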